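The gamma flask slowed.

| flask | Xa | Xb | Xc | time |
|---|---|---|---|---|
| gamma | 0.600 M | 0.660 M | 0.00120 M |  |
| theta | 0.300 M | 0.360 M | 0.00120 M |  |
| alpha | 1.80 M | 0.660 M | 0.00120 M |  |
| zeta | 0.600 M | 0.660 M | 6.00 × 10⁻⁴ M |  |
| eta | 0.600 M | 0.660 M | 0.00120 M | 38 h |

| run | time / h | [Xp] / M |
|---|---|---|
| gamma run | 1.4 | 0.0399 |
| gamma run | 4.4 | 0.1068 |
| gamma run | 8.4 | 0.1612 |
| gamma run | 13 | 0.2038 |
| gamma run | 19 | 0.2271 |
| theta run | 1.4 | 0.0196 |
| theta run | 4.4 | 0.0575 |
| theta run | 8.4 | 0.0884 |
| theta run | 13 | 0.1133 |
| theta run | 19 | 0.1280 |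
| alpha run | 1.4 | 0.0529 |
| alpha run | 4.4 | 0.1442 |
| alpha run | 8.4 | 0.2297 |
| alpha run | 13 | 0.2892 |
| alpha run | 19 | 0.3230 |
| zeta run | 1.4 | 0.0230 |
| zeta run | 4.4 | 0.0574 |
| zeta run | 8.4 | 0.0846 |
| zeta run | 13 | 0.1118 |
| zeta run | 19 | 0.1287 |

(each reading ± 0.002 M)

1. apparent order in [Xa] of the starting rate, round the charge of the gamma run (the rate where two percent of its Xa have turned into Xp) (one fixed amount of Xp, the same in the runs compared)
2. apparent order in [Xc] of the starting rate, round the charge of the gamma run (the rate where two percent of its Xa have turned into Xp)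
3. Xp in the eta run at 38 h, as a share of the Xa charged

- Overall: Xa + Xb -> Xp, with Xc as catalyst.
- Constant volume, constant temperature.
- An order is taken over about fifteen percent of the charge, up and down.

Before charging eta, the same mixture as gamma, I had to decide whether a wait of 38 h was worth it or whether the flask should come off near 19 h. In the gamma run, the net gain of Xp read 0.00926 M h⁻¹ between 8.4 h and 13 h, then 0.00388 M h⁻¹ between 13 h and 19 h. I placed each gain at the middle of its interval and drew a straight line through the two. That line reached zero at 19.8 h, which I called the turning time. It lay 0.800 h past the last gamma reading, so I took that reading as the top of the curve. My ceiling for this charge therefore read 37.9%, an estimate from the gamma readings: the share of the charged Xa standing as Xp when the net gain reaches zero.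

The forecast put the orders at 0.4 in Xa and 0.86 in Xc, and the eta flask at 41.2%. Its grounds, in its own words: “The likely cause is time-based catalyst death”. That share is what the fit with a catalyst dying by itself gives, and it stood higher than my ceiling. So I kept the charge of gamma and left eta to 38 h: a reading above the ceiling favours the forecast, and one below it means that Xp itself is lost.

The orders came out at 0.42 in Xa and 1.0 in Xc, and the eta flask gave 35.1%, which is 2.8 percentage points under the ceiling.

    Xc + Xa → E + Xh (110.5 L mol⁻¹ h⁻¹)
    E + Xb → Xp + Xc (63.00 L mol⁻¹ h⁻¹)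
    Xp → G (0.02948 h⁻¹)
    Xc + Xb → Q + Xb (0.1645 L mol⁻¹ h⁻¹)

So 18.2 h past the turning time read from the gamma run, the eta flask held less than the ceiling, and the main reason is the conversion of Xp into G. The ceiling did not mark the end of making: the eta flask without that step reached 70.5% at 38 h, twice the ceiling.

The data stem from a simulated flask on assumed constants; noise was put on by code.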